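# Proposed synthesis of the depside CNP0310773.0 by aryne carbomagnesiation–carboxylation

## The problem

Target 16 is a depside. Ring A (C1' carbonyl, C2' OH, C3' Cl, C4' OMe, C5' H, C6' pentyl) is joined through its C1' carboxyl as an aryl ester to the C4 oxygen of ring B, which is olivetolic acid (C1 CO2H, C2 OH, C6 pentyl). There is no stereocentre and no ring to close between the two halves, so the difficulties are regiochemical and chemoselective. Ring A carries five different substituents in a fixed order, and electrophilic substitution of a resorcylate cannot be relied on to place chlorine at C3' and not at C5'. The inter-ring ester is slow to form, because its carbonyl lies between the C2' hydroxyl and the C6' pentyl chain, and once formed it is an aryl ester that hydroxide, alkoxides and amines cleave. It must therefore be made late, without base, and at the C4 hydroxyl of ring B, not the C2 hydroxyl. Both 2-hydroxybenzoic acid units lose CO2 on heating or in strong acid, the aryl chloride restricts hydrogenation and halogen–metal exchange, and the free phenols restrict strong base and oxidants. The feature that opens the route is the C1'–C6' edge of ring A: the two carbon substituents sit on neighbouring carbons, C1' has an oxygen-bearing neighbour (C2') and C6' a hydrogen-bearing one (C5'). This is the pattern produced when a carbon nucleophile and a carbon electrophile add across a 3-alkoxyaryne. In addition, C3' lies between two oxygen-bearing carbons, so the O–Cl–O array is locally symmetric and the aryne precursor can be drawn from a symmetric arene.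

## Retrosynthesis

**Inter-ring ester.** The acid of ring B is masked as its benzyl ester, which takes 16 back to 15. The ester C(=O)–O bond between the C1' carbonyl and O4 is then cut, giving ring A acid 12 and ring B phenol 14. This cut comes first because it removes the most fragile bond and divides the molecule into two benzoates of similar size. Cutting a ring carbon–carbon bond instead would require an aromatic ring to be built on a molecule that already holds the labile ester. The forward reaction must acylate the one phenol that is not hydrogen-bonded to a carbonyl (C4–OH of 14) under acidic conditions. The final hydrogenolysis must stop before the C3' chloride is touched.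

**Ring B ester.** 14 comes from olivetolic acid 13 by cutting the benzyl–oxygen bond of the ester. The forward reaction only has to alkylate a carboxylate in the presence of two phenols, at a temperature below that of decarboxylation.

**C2' methyl ether.** 12 is traced to dimethyl ether 11 by cutting the O–CH3 bond at C2'. Two identical methyl ethers are preferred to two different protecting groups because they keep every earlier intermediate symmetric about the chlorine-bearing carbon. The two oxygens become different only when the carboxyl arrives next to one of them, and a chelating Lewis acid can then use that difference.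

**Key cut.** In 11 the C6'–pentyl bond and the C1'–CO2H bond are cut together. This leads to the 2-iodoaryl sulfonate 5, pentylmagnesium bromide 6 and carbon dioxide 7. Installing the two carbon groups one at a time would cost two separate metalation or coupling steps. The aryne route sets both in one flask and lets the C2' methoxy decide which carbon receives the nucleophile. The precursor 5 has neither carbon substituent and no carbon–carbon bond beyond its aromatic rings. The forward reaction needs exchange at iodine and not at chlorine, clean elimination of the sulfonate, nucleophile at C6' and electrophile at C1'.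

**Aryne precursor.** 5 is the sulfonate of iodophenol 4 (cut: S–O). 4 comes from the symmetric phenol 3 by cutting C–I, and 3 from commercial 2-chloro-1,3-dimethoxybenzene 1 by cutting the C–O bond at the one ring position that has no ortho substituent. Because 3 is symmetric, iodination at either free position gives the same compound. The chlorine and both oxygens of ring A are bought with 1, so no halogenation of an electron-rich ring with several open sites is ever needed.

## Roads not taken

**Alternative 1:** Ring A would be built as a dihydroresorcylate. Dimethyl malonate A3 adds to (E)-non-3-en-2-one A2 under methoxide (C1'–C6'), and Claisen closure of the methyl ketone onto a malonate ester (C2'–C3') gives the cyclic dione ester A1. Chlorination at the dione carbon, dehydrogenation, methylation of the unchelated hydroxyl and ester cleavage would then lead to 12.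
- Merits: the materials are cheap, no organometallic reagent or low temperature is needed, and the chlorine enters at the most nucleophilic carbon of a 1,3-dione, a site as well defined as in the chosen plan.
- Weak points: the aromatisation must remove two hydrogens from a 2-chloro-1,3-dione without losing or exchanging the chlorine, and the usual halogen-based dehydrogenations put this at risk. The methyl ester, flanked by a hydroxyl and a pentyl group, needs forcing hydrolysis at a stage where the acid decarboxylates easily. Two stereocentres are made and then erased.
- Comparison: the step count to 12 is about the same, and on scale and cost this road is better. The chosen plan offers a chlorine that is fixed from the first compound, no change of oxidation level, and direct delivery of the free acid from CO2.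

**Alternative 2:** Ring A would be grown on ring B. The aryl oct-2-ynoate A5 and the chlorinated bis(silyloxy)diene A6 undergo a thermal Diels–Alder reaction (C5'–C6' and C1'–C2'), and loss of trimethylsilanol gives the benzyl ester A4, which is the same compound as 15.
- Merits: this is the most convergent plan. The inter-ring ester is made from an unhindered ynoic acid, so the difficult acylation is avoided, and only hydrogenolysis remains after the key step.
- Weak points: A6 is a tetrasubstituted, hydrolytically fragile ketene acetal that has to be prepared in a few steps of its own. A5 is a β-alkyl ynoate and therefore a sluggish dienophile. Its aryl ester is an activated acyl donor that the ketene acetal can attack, and the free phenol of A5 can take up silyl groups.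
- Comparison: if the cycloaddition works, this road is shorter than the chosen one. Its risk falls on the last carbon–carbon bond formation, with all of ring B at stake. The chosen plan places its risk on a small precursor made in three steps, and every later step has close precedent in depside chemistry.

**Alternative 3:** A biomimetic road. Thermolysis of the diketo-dioxinone A8 releases an acylketene that the C4 hydroxyl of 14 captures. Base and then acid fold the resulting aryl trioxododecanoate by aldol closure (C1'–C6') to the depside A7. O-Methylation at C4' and chlorination at C3' would follow.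
- Merits: ketene capture makes the ester with no hindered acid involved, and the ring is assembled from an acyclic chain in one operation.
- Weak points: A7 lacks both the chlorine and the methyl group. Late chlorination must choose C3' over C5' and over C3 and C5 of ring B, all of which are activated positions. The aryl ester of the triketo chain is a good leaving group, so lactonisation to a pyrone with loss of the ring B phenol competes with the aldol closure. A8 also needs several steps.
- Comparison: the ester-forming step of this road is gentler than the acylation of the chosen plan. Its selectivity problem is moved to the end, where it is hardest to solve. The chosen plan has no such problem, because chlorine and both oxygens come from 1.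

Key step: step 4

Remark on the chemistry: the excess of 6 in step 4 is also carboxylated. The hexanoic acid so formed lies outside the equation of the step and is removed at purification.

## Route

Step 1
Reactants: 1 2-chloro-1,3-dimethoxybenzene
Product: 3 4-chloro-3,5-dimethoxyphenol, via aryl pinacol boronate 2 (not isolated)
Conditions: B2pin2 (1.0 equiv), [Ir(OMe)(cod)]2 (1.5 mol %), 4,4'-di-tert-butyl-2,2'-bipyridine (3 mol %), THF, 80 °C; then Oxone (2KHSO5·KHSO4·K2SO4), acetone/H2O, rt
Reagents that add atoms: bis(pinacolato)diboron, CC1(C)OB(OC1(C)C)B1OC(C)(C)C(C)(C)O1 (the boryl group of 2); potassium peroxymonosulfate KHSO5, [K+].[O-]S(=O)(=O)OO (the phenol oxygen of 3)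
Why: Iridium-catalysed C–H borylation is sterically controlled and takes the only C–H with no ortho substituent, the aryl chloride is inert to this catalyst, and the boronate is oxidised in the same flask to the phenol at the same carbon (one-pot borylation/oxidation).

Step 2
Reactants: 3 4-chloro-3,5-dimethoxyphenol
Product: 4 4-chloro-2-iodo-3,5-dimethoxyphenol
Conditions: N-iodosuccinimide (1.0 equiv), MeCN, −20 → 0 °C
Reagents that add atoms: N-iodosuccinimide, O=C1CCC(=O)N1I
Why: Electrophilic aromatic iodination; the two free positions are equivalent by symmetry and each is activated by the hydroxyl and both methoxy groups, so only one mono-iodide can form, and one equivalent at low temperature should hold the reaction at that stage.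

Step 3
Reactants: 4 4-chloro-2-iodo-3,5-dimethoxyphenol
Product: 5 4-chloro-2-iodo-3,5-dimethoxyphenyl 4-chlorobenzenesulfonate
Conditions: 4-ClC6H4SO2Cl, Et3N, DMAP (cat.), CH2Cl2, 0 °C → rt
Reagents that add atoms: 4-chlorobenzenesulfonyl chloride, O=S(=O)(Cl)c1ccc(Cl)cc1
Why: O-Sulfonylation of a phenol; the 4-chlorobenzenesulfonate is a leaving group good enough to depart from an ortho-magnesiated arene on warming, yet it resists attack by a Grignard reagent at sulfur at −78 °C.

Step 4
Reactants: 5 4-chloro-2-iodo-3,5-dimethoxyphenyl 4-chlorobenzenesulfonate; 6 pentylmagnesium bromide; 7 carbon dioxide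
Product: 11 3-chloro-2,4-dimethoxy-6-pentylbenzoic acid, via magnesiated aryl sulfonate 8 (not isolated), via 4-chloro-3,5-dimethoxybenzyne 9 (not isolated), via arylmagnesium bromide 10 (not isolated)
Conditions: 5 added to 6 (3.5 equiv), THF, −78 °C, then −78 °C → rt; CO2 gas (7), −40 °C → rt; 2 M HCl
Reagents that add atoms: none
Why: One equivalent of 6 exchanges the iodide, which lies between the sulfonate and a methoxy group and reacts far faster than the C3' chloride, to give 8 and 1-iodopentane. On warming, 8 loses magnesium 4-chlorobenzenesulfonate and forms aryne 9 with its triple bond between C1' and C6'. A second equivalent of 6 adds across this bond (carbomagnesiation) to give 10, which CO2 converts to the carboxylate and acid to 11. The closest known reactions are the generation of arynes from 2-iodoaryl sulfonates by iodine–magnesium exchange with addition of magnesium nucleophiles and electrophilic trapping, and the addition of Grignard reagents to arynes followed by an electrophile quench. No ring is closed and no stereocentre is formed. The selectivity needed is pentyl at C6' and magnesium at C1'. The C2' methoxy secures it: its inductive pull distorts the aryne so that C6', next to C5'–H, is the more electrophilic and less hindered end, and the charge arrives at C1' beside the C–O bond, where the methoxy oxygen can also coordinate magnesium. The chlorine at C3' has oxygen-bearing carbons on both sides and is meta to the magnesium of 10, so no second aryne can arise. Full exchange at −78 °C before warming keeps unreacted 5 from meeting 10.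

Step 5
Reactants: 11 3-chloro-2,4-dimethoxy-6-pentylbenzoic acid
Product: 12 3-chloro-2-hydroxy-4-methoxy-6-pentylbenzoic acid
Conditions: BCl3 (1 M in CH2Cl2, 2.5 equiv), CH2Cl2, −78 → 0 °C; H2O
Reagents that add atoms: none
Why: Chelation-controlled ether cleavage by BCl3 ortho to a carbonyl group; boron held on the carboxyl oxygen reaches only the C2' methoxy, which is also twisted out of conjugation by its two ortho neighbours and therefore more basic, while the C4' methoxy has no such assistance and should remain.

Step 6
Reactants: 13 olivetolic acid (2,4-dihydroxy-6-pentylbenzoic acid)
Product: 14 benzyl 2,4-dihydroxy-6-pentylbenzoate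
Conditions: BnBr (1.05 equiv), KHCO3, DMF, rt
Reagents that add atoms: benzyl bromide, BrCc1ccccc1
Why: SN2 alkylation of a carboxylate; hydrogencarbonate ionises the carboxylic acid but not the phenols, and room temperature avoids decarboxylation of the salicylic acid.

Step 7
Reactants: 12 3-chloro-2-hydroxy-4-methoxy-6-pentylbenzoic acid; 14 benzyl 2,4-dihydroxy-6-pentylbenzoate
Product: 15 benzyl 4-[(3-chloro-2-hydroxy-4-methoxy-6-pentylbenzoyl)oxy]-2-hydroxy-6-pentylbenzoate
Conditions: (CF3CO)2O, toluene, rt; aq. NaHCO3 work-up
Reagents that add atoms: none
Why: Esterification of a phenol through the mixed carboxylic–trifluoroacetic anhydride, the classical depside condensation; the C4 hydroxyl of 14 is the only phenol not hydrogen-bonded to a carbonyl, whereas the C2 hydroxyl of 14 and the C2' hydroxyl of 12 are chelated and hindered, and the acidic medium spares the aryl ester once it is formed.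

Step 8
Reactants: 15 benzyl 4-[(3-chloro-2-hydroxy-4-methoxy-6-pentylbenzoyl)oxy]-2-hydroxy-6-pentylbenzoate
Product: 16 4-[(3-chloro-2-hydroxy-4-methoxy-6-pentylbenzoyl)oxy]-2-hydroxy-6-pentylbenzoic acid
Conditions: H2 (1 atm), 10% Pd/C, EtOAc, rt, stopped when 15 is consumed
Reagents that add atoms: none
Why: Hydrogenolysis of a benzyl ester; the benzylic C–O bond is cleaved much faster than the C–Cl bond of an electron-rich arene in a neutral medium without base, and the inter-ring aryl ester is not affected.

## Compound list

1 | 2-chloro-1,3-dimethoxybenzene | COc1cccc(OC)c1Cl | starting material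
2 | 2-(4-chloro-3,5-dimethoxyphenyl)-4,4,5,5-tetramethyl-1,3,2-dioxaborolane | COc1cc(B2OC(C)(C)C(C)(C)O2)cc(OC)c1Cl | intermediate
3 | 4-chloro-3,5-dimethoxyphenol | COc1cc(O)cc(OC)c1Cl | intermediate
4 | 4-chloro-2-iodo-3,5-dimethoxyphenol | COc1cc(O)c(I)c(OC)c1Cl | intermediate
5 | 4-chloro-2-iodo-3,5-dimethoxyphenyl 4-chlorobenzenesulfonate | COc1cc(OS(=O)(=O)c2ccc(Cl)cc2)c(I)c(OC)c1Cl | intermediate
6 | pentylmagnesium bromide | CCCCC[Mg]Br | starting material
7 | carbon dioxide | O=C=O | starting material
8 | 2-(bromomagnesio)-4-chloro-3,5-dimethoxyphenyl 4-chlorobenzenesulfonate | COc1cc(OS(=O)(=O)c2ccc(Cl)cc2)c([Mg]Br)c(OC)c1Cl | intermediate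
9 | 4-chloro-3,5-dimethoxybenzyne (4-chloro-3,5-dimethoxy-1,2-didehydrobenzene) | COC1=C(Cl)C(OC)=CC#C1 | intermediate
10 | (3-chloro-2,4-dimethoxy-6-pentylphenyl)magnesium bromide | CCCCCc1cc(OC)c(Cl)c(OC)c1[Mg]Br | intermediate
11 | 3-chloro-2,4-dimethoxy-6-pentylbenzoic acid | CCCCCc1cc(OC)c(Cl)c(OC)c1C(=O)O | intermediate
12 | 3-chloro-2-hydroxy-4-methoxy-6-pentylbenzoic acid | CCCCCc1cc(OC)c(Cl)c(O)c1C(=O)O | intermediate
13 | olivetolic acid (2,4-dihydroxy-6-pentylbenzoic acid) | CCCCCc1cc(O)cc(O)c1C(=O)O | starting material
14 | benzyl 2,4-dihydroxy-6-pentylbenzoate | CCCCCc1cc(O)cc(O)c1C(=O)OCc1ccccc1 | intermediate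
15 | benzyl 4-[(3-chloro-2-hydroxy-4-methoxy-6-pentylbenzoyl)oxy]-2-hydroxy-6-pentylbenzoate | CCCCCc1cc(OC(=O)c2c(CCCCC)cc(OC)c(Cl)c2O)cc(O)c1C(=O)OCc1ccccc1 | intermediate
16 | 4-[(3-chloro-2-hydroxy-4-methoxy-6-pentylbenzoyl)oxy]-2-hydroxy-6-pentylbenzoic acid | CCCCCc1cc(OC(=O)c2c(CCCCC)cc(OC)c(Cl)c2O)cc(O)c1C(=O)O | target

## Step count and uncertain steps

Total: 8 steps. Longest linear sequence: 7 steps (steps 1, 2, 3, 4, 5, 7 and 8, from 1); step 6 is the one-step side branch from 13.

**Step 4 (key step).**
- What may go wrong: a primary alkyl Grignard reagent exchanges iodine more slowly than a secondary one. Exchange may therefore be incomplete when the mixture warms. The reagent can then attack the sulfonate at sulfur, or iodine can pass from unexchanged 5 to arylmagnesium 10. The aryne may also be captured by 8 or 10 in place of 6, or reduced by hydride transfer from the β-carbon of 6. Separation of 11 from the hexanoic acid formed from excess 6 may cost material.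
- Fallback, from 3 to 11 without an aryne: triflation (Tf2O, pyridine) would give 4-chloro-3,5-dimethoxyphenyl trifluoromethanesulfonate F1. Negishi coupling with pentylzinc bromide (from 6 and ZnBr2; PdCl2(dppf) cat., THF) should take place at the triflate, which palladium enters far more readily than the hindered, electron-rich chloride, and give 2-chloro-1,3-dimethoxy-5-pentylbenzene F2. This arene is again symmetric, so N-bromosuccinimide can give only 2-bromo-4-chloro-3,5-dimethoxy-1-pentylbenzene F3. Bromine–lithium exchange (n-BuLi, THF, −78 °C) and quenching with 7 would return to 11.

**Step 5.**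
- What may go wrong: loss of CO2 from the electron-rich salicylic acid as HCl accumulates, cleavage of both methyl ethers, or slow reaction if the boron carboxylate chelates poorly.
- Fallback, from 11 to 12 with an ester as the chelating group: alkylation of the carboxylate (allyl bromide, K2CO3, DMF) would give allyl 3-chloro-2,4-dimethoxy-6-pentylbenzoate F4. BCl3 at low temperature would then give allyl 3-chloro-2-hydroxy-4-methoxy-6-pentylbenzoate F5. Removal of the allyl group with Pd(PPh3)4 and PhSO2Na in THF/MeOH, followed by acidification, would come back at 12.

**Step 7.**
- What may go wrong: low conversion of an acid with two ortho substituents, self-acylation through the C2' hydroxyl of 12, acylation at the C2 hydroxyl of 14, or decarboxylation of 12 in the trifluoroacetic acid that forms.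
- Fallback, from 11 to 15, bypassing steps 5 and 7: oxalyl chloride with catalytic DMF would give 3-chloro-2,4-dimethoxy-6-pentylbenzoyl chloride F6, which has no free hydroxyl. Acylation of 14 (Et3N, DMAP cat., CH2Cl2) would give benzyl 4-[(3-chloro-2,4-dimethoxy-6-pentylbenzoyl)oxy]-2-hydroxy-6-pentylbenzoate F7. BCl3 at −78 °C, now anchored on the inter-ring ester carbonyl, would remove the C2' methyl group and come back at 15.

**Step 8.**
- What may go wrong: hydrodechlorination at C3' competing with debenzylation, in particular if the reaction is left after 15 is consumed.
- Fallback, from 13 to 16 without hydrogen: alkylation with allyl bromide and KHCO3 in DMF would give allyl 2,4-dihydroxy-6-pentylbenzoate F8. Condensation with 12 under the conditions of step 7 would give allyl 4-[(3-chloro-2-hydroxy-4-methoxy-6-pentylbenzoyl)oxy]-2-hydroxy-6-pentylbenzoate F9. Deallylation with Pd(PPh3)4 (zerovalent palladium) and PhSO2Na, then acidification, would come back at 16 with the chloride untouched.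

## Further compounds

F1 | step 4 | 4-chloro-3,5-dimethoxyphenyl trifluoromethanesulfonate | COc1cc(OS(=O)(=O)C(F)(F)F)cc(OC)c1Cl
F2 | step 4 | 2-chloro-1,3-dimethoxy-5-pentylbenzene | CCCCCc1cc(OC)c(Cl)c(OC)c1
F3 | step 4 | 2-bromo-4-chloro-3,5-dimethoxy-1-pentylbenzene | CCCCCc1cc(OC)c(Cl)c(OC)c1Br
F4 | step 5 | allyl 3-chloro-2,4-dimethoxy-6-pentylbenzoate | CCCCCc1cc(OC)c(Cl)c(OC)c1C(=O)OCC=C
F5 | step 5 | allyl 3-chloro-2-hydroxy-4-methoxy-6-pentylbenzoate | CCCCCc1cc(OC)c(Cl)c(O)c1C(=O)OCC=C
F6 | step 7 | 3-chloro-2,4-dimethoxy-6-pentylbenzoyl chloride | CCCCCc1cc(OC)c(Cl)c(OC)c1C(Cl)=O
F7 | step 7 | benzyl 4-[(3-chloro-2,4-dimethoxy-6-pentylbenzoyl)oxy]-2-hydroxy-6-pentylbenzoate | CCCCCc1cc(OC(=O)c2c(CCCCC)cc(OC)c(Cl)c2OC)cc(O)c1C(=O)OCc1ccccc1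
F8 | step 8 | allyl 2,4-dihydroxy-6-pentylbenzoate | CCCCCc1cc(O)cc(O)c1C(=O)OCC=C
F9 | step 8 | allyl 4-[(3-chloro-2-hydroxy-4-methoxy-6-pentylbenzoyl)oxy]-2-hydroxy-6-pentylbenzoate | CCCCCc1cc(OC(=O)c2c(CCCCC)cc(OC)c(Cl)c2O)cc(O)c1C(=O)OCC=C
A1 | alternative 1 | methyl trans-4-hydroxy-2-oxo-6-pentylcyclohex-3-ene-1-carboxylate (racemic, one enantiomer drawn) | CCCCC[C@@H]1CC(O)=CC(=O)[C@H]1C(=O)OC
A2 | alternative 1 | (E)-non-3-en-2-one | CCCCC/C=C/C(C)=O
A3 | alternative 1 | dimethyl malonate | COC(=O)CC(=O)OC
A4 | alternative 2 | benzyl 4-[(3-chloro-2-hydroxy-4-methoxy-6-pentylbenzoyl)oxy]-2-hydroxy-6-pentylbenzoate | CCCCCc1cc(OC(=O)c2c(CCCCC)cc(OC)c(Cl)c2O)cc(O)c1C(=O)OCc1ccccc1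
A5 | alternative 2 | benzyl 2-hydroxy-4-(oct-2-ynoyloxy)-6-pentylbenzoate | CCCCCC#CC(=O)Oc1cc(O)c(C(=O)OCc2ccccc2)c(CCCCC)c1
A6 | alternative 2 | 2-chloro-3-methoxy-1,1-bis(trimethylsilyloxy)buta-1,3-diene | C=C(OC)C(Cl)=C(O[Si](C)(C)C)O[Si](C)(C)C
A7 | alternative 3 | benzyl 4-[(2,4-dihydroxy-6-pentylbenzoyl)oxy]-2-hydroxy-6-pentylbenzoate | CCCCCc1cc(OC(=O)c2c(CCCCC)cc(O)cc2O)cc(O)c1C(=O)OCc1ccccc1
A8 | alternative 3 | 6-(2,4-dioxononyl)-2,2-dimethyl-4H-1,3-dioxin-4-one | CCCCCC(=O)CC(=O)CC1=CC(=O)OC(C)(C)O1
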